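Follow the fraction of solid substrate left, not the target made.

| flask | solid substrate | protic impurity | remark | time |
|---|---|---|---|---|
| spring | 0.050 M | 0.025 M | run made earlier |  |
| autumn | 0.050 M | 0.10 M | run made earlier |  |
| flask | 0.050 M | 0.0500 M |  | 15 d |

| run | time / d | target / % | solid substrate / % |
|---|---|---|---|
| spring | 0.417 | 9.6 | 71.2 |
| spring | 0.625 | 13.8 | 57.1 |
| spring | 1.25 | 18.5 | 17.8 |
| spring | 2.50 | 9.5 | 0.2 |
| spring | 4.00 | 5.1 | 0 |
| spring | 8.00 | 1.8 | 0.1 |
| spring | 15.0 | 0.7 | 0.4 |
| autumn | 0.417 | 8.9 | 70.4 |
| autumn | 0.625 | 12.6 | 55.7 |
| autumn | 1.25 | 16.3 | 15.2 |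
| autumn | 2.50 | 7.9 | 0 |
| autumn | 4.00 | 3.2 | 0.7 |
| autumn | 8.00 | 0.8 | 0 |
| autumn | 15.0 | 0 | 0 |

(each reading ± 0.3 percentage points)

- given per volume of solution although it is solid: solid substrate
- the numbers in the tables scatter by 0.3 percentage points (one standard deviation)
- at the start none of the solid substrate is in solution

* time up to 15 d at which target stands highest
* the amount of target, in percent of the solid substrate charged, at that time

In the spring run, target reads 18.5% at 1.25 d, with solid substrate still present, but 9.5% at 2.50 d, when the solid substrate reading lies within scatter of zero. So I look for the peak near the moment the solid goes. Solid reads 17.8% in spring and 15.2% in autumn at 1.25 d, which bounds that moment from below. Its readings of 0.2% and 0% at 2.50 d lie within scatter of zero, which bounds it from above.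

To tighten this, I treat the fraction left as falling in a straight line, a zero-order loss. Between the first and third readings it falls by 0.641 d⁻¹ in spring and 0.663 d⁻¹ in autumn. Extended, the lines reach zero at 1.53 d and 1.48 d. Their mean is my solid-out time T for the flask, the time at which the fraction left reaches zero: 1.50 d. For the height in the flask I expect about the 16.3% to 18.5% read at 1.25 d in autumn and spring.

The forecast gives 1.3 d and 17.8%, holding that “Impurity lowers the target only modestly and does not shift the timing”. Its time stands earlier than my tightened bracket, and its height stands inside my range.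

The flask peaks at 1.52 d with 18.1%. Its solid substrate stands at 0.723% at 1.50 d and 0% at 1.52 d. T lies 0.0200 d before that peak.

    solid substrate ⇌ starting material, rate k1*(cs1 - [starting material]) while solid is left; crystals form when [starting material] > cs1 (solubility = 37.0 mM, k = 7.50 × 10⁻⁴ min⁻¹)
    starting material + target → side product (k = 0.130 M⁻¹ min⁻¹)
    starting material + protic impurity → quenched substrate (k = 0.0140 M⁻¹ min⁻¹)
    starting material ⇌ target (K = 2.20, k = 0.00280 min⁻¹)

For a neighbour flask with 0.020 M of solid substrate, assuming the same molar pace, I reckon T at 0.601 d. The autumn and spring target readings nearest that, at 0.625 d, recounted on the smaller charge give 31.5% to 34.5%. That neighbour flask's computed best is 33.4%.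

The numbers in the tables are simulated with made-up constants; scatter was added.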